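The target in the earlier runs does not account for what the starting material loses. At 12.0 d the spring run reads 27.9% of target and 34.9% of starting material, so 37.2% of the charge is neither. Divide that unseen share by the starting material left, and the last readings of spring, midnight and autumn give 1.07, 1.10 and 1.12. Their mean, 1.10, is a reading with the scatter of the tables in it, and I call it the missing ratio.

| setting | spring | midnight | autumn | flask |
|---|---|---|---|---|
| starting material | 0.010 M | 0.015 M | 0.020 M | 0.020 M |
| partner | 0.020 M | 0.020 M | 0.020 M | 0.0200 M |
| second substrate | 0.020 M (fed, over 2.5 h) | 0.020 M (fed, over 2.5 h) | 0.040 M (fed, over 2.5 h) | 0.0200 M (fed, over 2.5 h) |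
| remark | run made earlier; the fed solution adds 0.20 times the starting volume | run made earlier; the fed solution adds 0.20 times the starting volume | run made earlier; the fed solution adds 0.20 times the starting volume | the fed solution adds 0.20 times the starting volume |
| time |  |  |  | 15 d |

| run | time / d | starting material / % | target / % |
|---|---|---|---|
| spring | 1.04 | 45.9 | 38.3 |
| spring | 1.67 | 42.0 | 36.2 |
| spring | 2.00 | 40.4 | 34.7 |
| spring | 3.00 | 38.3 | 32.3 |
| spring | 5.00 | 37.2 | 30.3 |
| spring | 8.00 | 35.2 | 29.9 |
| spring | 12.0 | 34.9 | 27.9 |
| midnight | 0.625 | 52.7 | 35.3 |
| midnight | 1.67 | 43.8 | 33.6 |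
| midnight | 3.00 | 39.6 | 30.2 |
| midnight | 5.00 | 36.6 | 28.8 |
| midnight | 8.00 | 35.6 | 26.9 |
| midnight | 10.0 | 34.8 | 27.8 |
| midnight | 12.0 | 34.4 | 27.9 |
| autumn | 1.04 | 52.3 | 29.4 |
| autumn | 1.67 | 47.3 | 28.4 |
| autumn | 3.00 | 42.6 | 26.0 |
| autumn | 6.00 | 39.2 | 23.4 |
| autumn | 12.0 | 36.4 | 22.7 |

(scatter of a reading: 0.5 percentage points)

* share of the starting material used up at 15 d
* target at 15 d, in percent of the starting material charged

Now climb the ladder of times. The feed ends after 2.5 h, before the earliest reading at 0.625 d. The highest target reading in spring, 38.3%, stands at 1.04 d, and the target then drifts down. The missing ratio is still climbing after the feed has ended: spring reads 0.519 at 1.67 d, about half its last value. On the top rung, spring's starting material moves from 35.2% to 34.9% between 8.00 d and 12.0 d, less than the scatter of 0.5 percentage points. You can therefore read the plateau of these runs as a rule, for the time after the missing ratio has stopped moving: starting material left, in percent of its charge, is the charge less the target, divided by one plus the missing ratio.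

The forecast gives 63.5% used up and 26.5% of target at 15 d, on this ground: “That looks like an equilibrium or a self-limiting process”. My own reckoning, fed with that target, leaves 35.1% and so uses up 64.9%, slightly more than the forecast says.

The flask gives 64.5% used up and 25.6% of target.

    starting material + partner ⇌ target (K = 73.0 M⁻¹, k = 0.00130 M⁻¹ s⁻¹)
    second substrate + partner ⇌ second product (K = 18.0 M⁻¹, k = 6.70 × 10⁻⁴ M⁻¹ s⁻¹)
    starting material ⇌ dormant form (K = 1.10, k = 3.70 × 10⁻⁶ s⁻¹)

The exchange of starting material with dormant form, by this step alone, has a relaxation half-life of 1.14 d, short against the 15 d of the flask. The flask holds 36.0% starting material and 38.0% dormant form at 7.50 d, and 35.5% and 39.0% at 15.0 d. With its target, the rule leaves 35.4%, and the flask holds 35%. A neighbour with c(partner) = 0.050 M ends above the forecast's target, with 49.3% of target; the rule then leaves 24.1%, and that neighbour holds 24.2% of its starting material.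

The data come from a simulation with constants of no real substance; noise was put on by code.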